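The red run holds more impurity and is warmer than the green run, yet at 4.00 min it shows 15.5% of left-handed product against the green run's 15.1%, so before I settle the next charge I want a number that puts these two runs side by side.

| flask | left-handed substrate | right-handed substrate | solid reagent | free catalyst | impurity | temperature | remark | time |
|---|---|---|---|---|---|---|---|---|
| green | 0.50 mM | 0.50 mM | 2.2 equiv | 17 mol% | 12 µM | −20 °C | run made earlier |  |
| red | 0.50 mM | 0.50 mM | 2.2 equiv | 17 mol% | 27 µM | 13 °C | run made earlier |  |
| Thursday's | 0.50 mM | 0.50 mM | 2.20 equiv | 17 mol% | 18 µM | 25 °C |  | 4.0 min |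
| Friday's | 0.50 mM | 0.50 mM | 2.20 equiv | 17 mol% | 18 µM | −5 °C |  | 4.0 min |
| Wednesday's | 0.50 mM | 0.50 mM | 2.20 equiv | 17 mol% | 18 µM | −35 °C |  | 4.0 min |

| run | time / min | left-handed product / % | left-handed substrate / % |
|---|---|---|---|
| green | 4.00 | 15.1 | 35.1 |
| green | 6.00 | 22.8 | 27.7 |
| green | 8.00 | 29.7 | 21.4 |
| green | 12.0 | 40.1 | 11.6 |
| green | 20.0 | 50.9 | 3.7 |
| green | 30.0 | 55.9 | 1.3 |
| green | 50.0 | 59.8 | 0.7 |
| red | 0.833 | 2.4 | 48.4 |
| red | 1.33 | 3.8 | 46.5 |
| red | 1.50 | 4.8 | 45.9 |
| red | 2.50 | 9.0 | 43.9 |
| red | 4.00 | 15.5 | 40.1 |
| red | 5.00 | 19.6 | 38.1 |
| red | 10.0 | 36.7 | 28.3 |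

(standard deviation of a reading: 0.3 percentage points)

- free catalyst is single-handed; left-handed substrate and right-handed substrate are mirror images of each other, charged as a racemate, each of them at the stated concentration
- as a solid, counted per litre of solution: solid reagent
- what was read earlier has a scatter of 0.3 percentage points, one standard deviation
- at the start none of the solid reagent is in solution

- which flask leads in amount of left-handed product, in percent of the left-handed substrate and right-handed substrate together charged ("all alike" within 1.5 percentage points) (Thursday's / Friday's / Wednesday's / all alike)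
- how much left-handed product is there at the end, in percent of the left-handed substrate and right-handed substrate together charged: Thursday's
- how much left-handed product is there at the end, in percent of the left-handed substrate and right-handed substrate together charged: Friday's
- how much left-handed product is there at the end, in percent of the left-handed substrate and right-handed substrate together charged: Wednesday's

Thursday's, Friday's and Wednesday's flasks, charged alike, each keep 67.0 µM of surviving catalyst, meaning the catalyst charged minus the impurity, if each impurity takes out one catalyst for good; on the same assumption the green run keeps 73.0 µM and the red run 58.0 µM. Since this quantity is equal in the three flasks, I leave the charge as it stands and let temperature be the one change. Friday's flask is warmer than the green run and colder than the red run, so I scale each run's product by surviving catalyst and get a bracket for Friday's from 13.9% to 17.9%. Thursday's and Wednesday's flasks lie outside the two temperatures read, and for them I commit to no figure.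

The forecast says all alike, with 15.6% for Thursday's, 15.3% for Friday's and 14.4% for Wednesday's, on the ground that “This looks like a supply limit”; its Friday's figure stands inside my bracket.

The flasks give 12.0% for Thursday's, 16.8% for Friday's and 11.2% for Wednesday's, so Friday's leads.

    partner + free catalyst + left-handed substrate → free catalyst + left-handed product (k = 1.00 × 10⁶ M⁻² s⁻¹, Ea = 15.0 kJ mol⁻¹)
    partner + free catalyst + right-handed substrate → free catalyst + right-handed product (k = 56000 M⁻² s⁻¹, Ea = 15.0 kJ mol⁻¹)
    left-handed substrate ⇌ right-handed substrate (k = 0.0270 s⁻¹, Ea = 73.0 kJ mol⁻¹)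
    free catalyst + impurity → spent catalyst (k = 4.50 × 10⁵ M⁻¹ s⁻¹, Ea = 13.0 kJ mol⁻¹)
    partner → decomposed reagent (k = 0.0480 s⁻¹, Ea = 74.0 kJ mol⁻¹)
    solid reagent ⇌ partner, rate k6*(cs6 - [partner]) while solid is left; crystals form when [partner] > cs6 (solubility = 0.180 mM, k = 0.00840 s⁻¹)
    (constants at 25 °C)

Free catalyst in Thursday's flask stands at 78.8% of its charge, as surviving catalyst gave (78.8%), and Friday's flask shows 78.8%. Yet at 4.00 min, the one time at which I compare them, product made per decomposed reagent, a branching ratio, is 0.684 in Thursday's flask against 8.88 in Friday's. In the neighbour of Thursday's charged with 29 mol% of catalyst, surviving catalyst is 127 µM, which scales Thursday's ratio to 1.30; the computed ratio is 1.25, with 17.0% of left-handed product.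

The data were computed on assumed constants; scatter was added.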